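The data were computed on assumed constants, and the scatter is random.

Q and G, the products, are mirror images, made from the racemate of E and J by single-handed X.

| setting | south | west | north | flask |
|---|---|---|---|---|
| E | 18 mM | 70 mM | 35 mM | 35 mM |
| J | 18 mM | 70 mM | 35 mM | 35 mM |
| X | 105 mM | 105 mM | 160 mM | 105 mM |
| remark | run made earlier | run made earlier | run made earlier |  |
| time |  |  |  | 25 min |

| run | time / min | Q / % | G / % |
|---|---|---|---|
| south | 0.833 | 50.6 | 47.5 |
| south | 2.50 | 49.1 | 49.4 |
| south | 4.00 | 48.6 | 51.1 |
| south | 6.00 | 48.9 | 49.7 |
| south | 10.0 | 49.8 | 49.6 |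
| south | 12.0 | 51.2 | 50.3 |
| south | 15.0 | 50.6 | 51.6 |
| west | 0.833 | 37.1 | 37.0 |
| west | 2.50 | 37.0 | 36.8 |
| west | 4.00 | 38.1 | 37.3 |
| west | 6.00 | 36.7 | 38.6 |
| west | 10.0 | 38.8 | 36.9 |
| west | 12.0 | 37.2 | 36.8 |
| west | 15.0 | 35.6 | 38.4 |
| north | 3.00 | 47.7 | 49.2 |
| north | 6.00 | 49.4 | 47.9 |
| north | 10.0 | 50.7 | 48.9 |
| north | 12.0 | 51.1 | 51.7 |
| north | 15.0 | 51.9 | 50.7 |

(readings scatter by 1 percentage point)

- X is single-handed; E and J are mirror images of each other, charged as a racemate, each of them at the stated concentration
- the earlier runs were read with a standard deviation of 1 percentage point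
- the handed part of X does not stay in what it makes, so the products of the two hands are mirror images too

- how much Q there is at 25 min, in percent of the E and J together charged
- how much G there is at 25 min, in percent of the E and J together charged

You can get the answer from a chain of three estimates. First, take the west run, where X is short: 105 mM of X meets 140 mM of E and J together. At 0.833 min, Q reads 37.1% and G reads 37.0%, which makes 104 mM of product. So the rate of X use divided by the rate of product making reads one, and time drops out. Second, Q and G read alike in that pair, so give each half of the product. Third, the flask has 1.50 as its cover c, the X charged divided by the E and J together charged. With c above one, the substrate goes first, and my estimate is 50.0% of each product.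

The weak link is time: c tells how much product a flask can reach, not when. But the west run already read that product at 0.833 min, from the same charge of X as the flask, and the asked time is 30.0 times longer. So the estimate stands.

The forecast agrees, with 50% of Q and 50% of G, since the flask “should therefore go to completion well before 25 min”.

The flask gives 50.0% of Q and 50.0% of G.

    X + E → Q (k = 1.58 /M/s)
    X + J → G (k = 0.592 /M/s)
    E ⇌ J (k = 0.656 /s)
    X → L (k = 4.14 × 10⁻⁵ /s)
    Q ⇌ G (k = 0.0438 /s)

The cover leaves 33.3% of the X charge, and the flask holds 31.3% at 25.0 min, beside 2.15 mM of L. Now charge 42 mM of X to the same flask. Then c is 0.600, below one, so X is the limiting reagent and the rule gives 30.0% of each product. That neighbour gives 30.0% of Q and 30.0% of G at 25.0 min, with X at 0% of its charge and E at 20.0%.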